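Amounts are best counted by what is left: with f the fraction of starting material left, ln(1/f) grows in a straight line under pseudo-first-order decay, and target is a share of what has gone.

| flask | starting material | reagent | second substrate | remark | time |
|---|---|---|---|---|---|
| theta | 0.013 M | 0.0077 M | 2.6 mM | run made earlier |  |
| delta | 0.013 M | 0.021 M | 2.6 mM | run made earlier |  |
| gamma | 0.0069 M | 0.0137 M | 2.6 mM | run made earlier |  |
| birch | 0.0030 M | 0.00600 M | 2.60 mM |  | 25 h |
| ash | 0.013 M | 0.0137 M | 2.60 mM |  | 25 h |

| run | time / h | target / % | starting material / % |
|---|---|---|---|
| theta | 1.33 | 4.0 | 91.7 |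
| theta | 3.00 | 7.7 | 84.9 |
| theta | 8.00 | 18.3 | 71.0 |
| theta | 20.0 | 27.4 | 57.0 |
| delta | 1.33 | 11.5 | 84.6 |
| delta | 3.00 | 22.0 | 71.3 |
| delta | 8.00 | 37.6 | 48.5 |
| delta | 20.0 | 46.0 | 25.4 |
| gamma | 1.33 | 7.3 | 87.6 |
| gamma | 3.00 | 14.8 | 76.1 |
| gamma | 8.00 | 30.0 | 56.6 |
| gamma | 20.0 | 42.4 | 33.7 |

(scatter of a reading: 0.5 percentage points)

1. which one finishes higher in amount of target, in percent of the starting material charged ("neither" within 2 percentage points) (birch / ash / neither)
2. amount of target at the end, in percent of the starting material charged, birch
3. amount of target at the end, in percent of the starting material charged, ash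

- the numbers in the tables scatter with a standard deviation of 0.5 percentage points

1. I call ln(1/f) the log-left. At 20.0 h it reads 0.562 in theta and 1.37 in delta, two runs with ash's charges of starting material and second substrate.

2. Ash's reagent lies 0.451 of the way from theta to delta. Assuming a straight line in reagent, I put ash's log-left at that time at 0.927, so f is 39.6%. Since f only falls, this is my upper limit for f at 25 h.

3. Between the last two readings the log-left climbs 0.0183 /h in theta and 0.0539 /h in delta, which gives ash 0.0344 /h. In theta this rate is lower than the 0.0358 /h of the interval before, so holding it steady overshoots. That gives a lower limit for f of 33.3%.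

4. The last readings give a selectivity, target per starting material gone, of 0.617 in delta and 0.640 in gamma. Assuming, without proof, that ash's selectivity lies between these two readings, I estimate its target at 37.3% to 42.7%.

5. The forecast gives ash 39.5%, inside my estimated span, and birch 33%, which I have not reckoned: “Ash finishes higher”.

Result: ash finishes higher, with birch at 31.3% and ash at 42.2%, both inside the forecast's ranges. Ash keeps 36.2% of its starting material, a log-left of 1.02, inside the bracket. Its selectivity is 0.662, higher than both readings of step 4, so my assumption there fails for ash.

    starting material + reagent → target (k = 4.80 /M/h)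
    second substrate + reagent → second product (k = 9.20 /M/h)
    starting material + second substrate → cross product (k = 15.0 /M/h)
    second substrate ⇌ dormant form (K = 11.0, k = 0.0800 /h)
    reagent + target → over-reaction product (k = 2.40 /M/h)

In ash, the step to target uses starting material 1.7 times as fast as the step to cross product at the start, and 57 times as fast at 25.0 h. By then 0.910% of the second substrate is left, and cross product stands at 9.42%.

Ash read at 15 h: taking the climb back from 0.927 gives a log-left of 0.755, so f is 47.0%. That flask holds 46.5% starting material and 37.0% target.

All runs are calculated for an exercise.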